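Ring A, the terminal phloroglucinol, is cut at its C1–C2 bond. C1 carries the ether oxygen to ring B and lies between the C2 and C6 hydroxyls, and the 2,4,6-oxygen pattern is that of a triketide. One intramolecular Claisen condensation joins the aryloxy-bearing terminal carbon of a linear ester to the ester carbon and closes ring A onto an oxygen that was attached earlier by plain SN2 etherification. The precursor is methyl 6-aryloxy-3,5-dioxohexanoate carried as its C3 methyl enol ether, so that C2 cannot be enolised and O-acylation stays reversible. The AB phenol is then coupled with a CDEF bromide and all fifteen methyl ethers are cleaved last.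

Key step: step 6

Remark: the target has no stereocentre and no configurationally stable axis, so there is no enantiomer to select; rings are lettered A to F in the order of the SMILES string.

Step 1
Reactants: 1 syringaldehyde (4-hydroxy-3,5-dimethoxybenzaldehyde)
Product: 2 4-(benzyloxy)-3,5-dimethoxybenzaldehyde
Conditions: BnBr, K2CO3, DMF, 60 °C
Reagents that add atoms: benzyl bromide, BrCc1ccccc1
Why: Williamson etherification of the acidic para-formyl phenol should go cleanly and puts the only hydrogenolysable group on the future ring B C4 oxygen.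

Step 2
Reactants: 2 4-(benzyloxy)-3,5-dimethoxybenzaldehyde
Product: 4 4-(benzyloxy)-3,5-dimethoxyphenol, via aryl formate 3 (not isolated)
Conditions: mCPBA, CH2Cl2, 0 °C to rt; aq. NaHCO3 wash; then K2CO3 (cat.), MeOH, rt
Reagents that add atoms: 3-chloroperbenzoic acid, OOC(=O)c1cccc(Cl)c1
Why: Baeyer–Villiger oxidation of an electron-rich benzaldehyde proceeds with aryl migration, and methanolysis of the formate frees the ring B C1 phenol.

Step 3
Reactants: 4 4-(benzyloxy)-3,5-dimethoxyphenol; 5 ethyl bromoacetate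
Product: 7 2-[4-(benzyloxy)-3,5-dimethoxyphenoxy]acetic acid, via ethyl ester 6 (not isolated)
Conditions: K2CO3, acetone, reflux; then LiOH, THF/H2O, rt; 1 M HCl
Reagents that add atoms: lithium hydroxide, [Li+].[OH-]
Why: Williamson SN2 etherification of the unhindered phenoxide with the α-bromo ester, followed by saponification, makes at an sp3 carbon the C–O bond that will become the crowded ring A C1–O bond.

Step 4
Reactants: 8 methyl (2E)-3-methoxybut-2-enoate
Product: 9 1,3-dimethoxy-1-(trimethylsilyloxy)buta-1,3-diene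
Conditions: LDA, THF, −78 °C; TMSCl, −78 °C to rt; distillation
Reagents that add atoms: chlorotrimethylsilane, C[Si](C)(C)Cl
Why: γ-Deprotonation of the β-methoxy enoate and O-silylation of the dienolate should give the silyl ketene acetal diene, a C4-nucleophilic equivalent of an acetoacetate whose C3 oxygen is already methylated.

Step 5
Reactants: 7 2-[4-(benzyloxy)-3,5-dimethoxyphenoxy]acetic acid; 9 1,3-dimethoxy-1-(trimethylsilyloxy)buta-1,3-diene
Product: 11 methyl (2E)-6-[4-(benzyloxy)-3,5-dimethoxyphenoxy]-3-methoxy-5-oxohex-2-enoate, via acid chloride 10 (not isolated)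
Conditions: (COCl)2, DMF (cat.), CH2Cl2, 0 °C to rt, evaporate; 9, CH2Cl2, −78 °C to rt; aq. NaHCO3
Reagents that add atoms: none
Why: The diene should attack the acid chloride through its terminal carbon (vinylogous Mukaiyama-type γ-acylation of a silyl dienol ether), and loss of Me3SiCl restores the conjugated β-methoxy enoate, of which the E isomer is the stable one.

Step 6
Reactants: 11 methyl (2E)-6-[4-(benzyloxy)-3,5-dimethoxyphenoxy]-3-methoxy-5-oxohex-2-enoate
Product: 13 2-[4-(benzyloxy)-3,5-dimethoxyphenoxy]-5-methoxybenzene-1,3-diol, via cyclohexenedione tautomer 12 (not isolated)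
Conditions: NaOMe (4 equiv), MeOH, 65 °C, Ar; then 1 M HCl, 0 °C
Reagents that add atoms: none
Why: Proposed new method: methoxide reversibly forms the C4 and C6 enolates of 11, and only the C6 enolate, which the aryloxy oxygen makes more accessible than an ordinary ketone α-carbon, can reach the ester carbon C1, where it adds and expels methoxide to give dione 12, whose enolisation to the aromatic bis-phenoxide makes the closure irreversible. The closest known reactions are the alkoxide-mediated Claisen (Dieckmann-type) cyclisation of 5-oxo esters to cyclohexane-1,3-diones, the Mg(OMe)2-induced closure of 3,5,7-triketo esters to acylphloroglucinols and the methoxide-induced conversion of 4-methoxy-6-methyl-2-pyrone into 5-methoxyresorcinol, none of which has an aryloxy group on the attacking carbon. Ring A closes in the 6-(enolendo)-exo-trig mode, and no stereocentre remains after aromatisation. The selectivity needed is C-acylation from C6 against O-acylation from the C5 enolate oxygen, and it is secured thermodynamically, because O-acylation gives a neutral 4-methoxy-2-pyrone that methoxide reopens to the same enolate, whereas a free C3 carbonyl would end as an inert pyronate and would let C2 deprotonation silence the ester. The C3 enol ether removes the acidic C2 methylene, its E geometry holds C1 and C4 cis as the ring requires, and conjugate addition of methoxide at C3 only gives the 3,3-dimethoxy ester, a plain 5-oxo ester that should close the same way. Methyl ester, methyl enol ether and methoxide are matched so that every exchange is degenerate.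

Step 7
Reactants: 13 2-[4-(benzyloxy)-3,5-dimethoxyphenoxy]-5-methoxybenzene-1,3-diol
Product: 14 2-[4-(benzyloxy)-3,5-dimethoxyphenoxy]-1,3,5-trimethoxybenzene
Conditions: Me2SO4, K2CO3, acetone, reflux
Reagents that add atoms: dimethyl sulfate, COS(=O)(=O)OC
Why: Williamson O-methylation with a hard electrophile and a weak base in acetone should cap both phenols of the resorcinol without C-alkylation.

Step 8
Reactants: 14 2-[4-(benzyloxy)-3,5-dimethoxyphenoxy]-1,3,5-trimethoxybenzene
Product: 15 2,6-dimethoxy-4-(2,4,6-trimethoxyphenoxy)phenol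
Conditions: H2 (1 atm), 10% Pd/C, EtOAc/MeOH, rt
Reagents that add atoms: none
Why: Hydrogenolysis of the benzyl aryl ether frees the ring B C4 phenol and leaves methyl and diaryl ethers untouched.

Step 9
Reactants: 16 (3,4,5-trimethoxyphenyl)boronic acid; 17 4-bromo-2,6-dimethoxyphenol
Product: 18 5-bromo-1,3-dimethoxy-2-(3,4,5-trimethoxyphenoxy)benzene
Conditions: Cu(OAc)2 (0.5 equiv), pyridine, 4 Å MS, CH2Cl2, O2 (1 atm), rt
Reagents that add atoms: none
Why: Chan–Lam O-arylation joins the di-ortho-methoxy phenol (ring E) to the unhindered arylboron partner (ring F) at room temperature and does not touch the aryl bromide.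

Step 10
Reactants: 18 5-bromo-1,3-dimethoxy-2-(3,4,5-trimethoxyphenoxy)benzene
Product: 21 [3,5-dimethoxy-4-(3,4,5-trimethoxyphenoxy)phenyl]boronic acid, via aryllithium 19 (not isolated), via lithium triisopropoxyborate 20 (not isolated)
Conditions: n-BuLi, THF, −78 °C; B(OiPr)3, −78 °C to rt; 1 M HCl
Reagents that add atoms: triisopropyl borate, CC(C)OB(OC(C)C)OC(C)C; water, O
Why: Bromine–lithium exchange, trapping of the aryllithium by the borate and acidic hydrolysis is the standard way from an aryl bromide to the boronic acid.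

Step 11
Reactants: 22 5-bromo-1,2,3-trimethoxybenzene
Product: 24 6-bromo-2,3,4-trimethoxybenzaldehyde, via α-chloro ether 23 (not isolated)
Conditions: Cl2CHOMe, TiCl4, CH2Cl2, −10 °C to rt; ice water
Reagents that add atoms: dichloromethyl methyl ether, COC(Cl)Cl; water, O
Why: Rieche formylation can only enter at the two equivalent free positions, each ortho and para to a methoxy group, which places the formyl group (the latent ring D C6 oxygen) next to the bromine (ring D C1).

Step 12
Reactants: 24 6-bromo-2,3,4-trimethoxybenzaldehyde; 17 4-bromo-2,6-dimethoxyphenol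
Product: 25 6-(4-bromo-2,6-dimethoxyphenoxy)-2,3,4-trimethoxybenzaldehyde
Conditions: CuI (10 mol%), picolinic acid (20 mol%), K3PO4, DMSO, 90 °C
Reagents that add atoms: none
Why: In this Ullmann-type copper-catalysed O-arylation the ortho-formyl bromide of 24 is activated while the bromide of the phenoxide partner is switched off by its para oxygen, so the ring C C4–O–ring D C1 ether is made on small fragments.

Step 13
Reactants: 25 6-(4-bromo-2,6-dimethoxyphenoxy)-2,3,4-trimethoxybenzaldehyde
Product: 27 6-(4-bromo-2,6-dimethoxyphenoxy)-2,3,4-trimethoxyphenol, via aryl formate 26 (not isolated)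
Conditions: mCPBA, CH2Cl2, 0 °C; aq. NaHCO3 wash; then K2CO3 (cat.), MeOH, rt
Reagents that add atoms: 3-chloroperbenzoic acid, OOC(=O)c1cccc(Cl)c1
Why: Baeyer–Villiger oxidation with migration of the di-ortho-oxygenated aryl group, then formate methanolysis, turns the formyl group into the ring D C6 hydroxyl.

Step 14
Reactants: 27 6-(4-bromo-2,6-dimethoxyphenoxy)-2,3,4-trimethoxyphenol; 21 [3,5-dimethoxy-4-(3,4,5-trimethoxyphenoxy)phenyl]boronic acid
Product: 28 5-bromo-2-{2-[3,5-dimethoxy-4-(3,4,5-trimethoxyphenoxy)phenoxy]-3,4,5-trimethoxyphenoxy}-1,3-dimethoxybenzene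
Conditions: Cu(OAc)2 (0.5 equiv), pyridine, 4 Å MS, CH2Cl2, O2 (1 atm), rt
Reagents that add atoms: none
Why: A second Chan–Lam O-arylation couples the flanked ring D phenol with the unhindered EF boronic acid and again spares the ring C bromide.

Step 15
Reactants: 15 2,6-dimethoxy-4-(2,4,6-trimethoxyphenoxy)phenol; 28 5-bromo-2-{2-[3,5-dimethoxy-4-(3,4,5-trimethoxyphenoxy)phenoxy]-3,4,5-trimethoxyphenoxy}-1,3-dimethoxybenzene
Product: 29 pentadeca-O-methyl ether of the target (2-[4-(4-{2-[3,5-dimethoxy-4-(3,4,5-trimethoxyphenoxy)phenoxy]-3,4,5-trimethoxyphenoxy}-3,5-dimethoxyphenoxy)-3,5-dimethoxyphenoxy]-1,3,5-trimethoxybenzene)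
Conditions: CuI (20 mol%), picolinic acid (40 mol%), K3PO4, DMSO, 100 °C, Ar
Reagents that add atoms: none
Why: Ullmann-type O-arylation under conditions suited to 2,6-disubstituted phenols joins the ring B C4 oxygen to ring C C1, an aryl bromide with two free ortho positions.

Step 16
Reactants: 29 pentadeca-O-methyl ether of the target
Product: 30 target CNP0175585.0 (2-[4-(4-{2-[3,5-dihydroxy-4-(3,4,5-trihydroxyphenoxy)phenoxy]-3,4,5-trihydroxyphenoxy}-3,5-dihydroxyphenoxy)-3,5-dihydroxyphenoxy]benzene-1,3,5-triol)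
Conditions: BBr3 (2 equiv per OMe), CH2Cl2, −78 °C to rt, Ar; then H2O, 0 °C
Reagents that add atoms: none
Why: Lewis-acid ether cleavage with BBr3 (bromide attack at methyl) should remove all fifteen methyl groups and leave the five diaryl ether bonds, which offer no sp3 carbon to attack, in place.

Compound list

1 | syringaldehyde (4-hydroxy-3,5-dimethoxybenzaldehyde) | COc1cc(C=O)cc(OC)c1O | starting material
2 | 4-(benzyloxy)-3,5-dimethoxybenzaldehyde | COc1cc(C=O)cc(OC)c1OCc1ccccc1 | intermediate
3 | 4-(benzyloxy)-3,5-dimethoxyphenyl formate | COc1cc(OC=O)cc(OC)c1OCc1ccccc1 | intermediate (not isolated)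
4 | 4-(benzyloxy)-3,5-dimethoxyphenol | COc1cc(O)cc(OC)c1OCc1ccccc1 | intermediate
5 | ethyl bromoacetate | CCOC(=O)CBr | starting material
6 | ethyl 2-[4-(benzyloxy)-3,5-dimethoxyphenoxy]acetate | CCOC(=O)COc1cc(OC)c(OCc2ccccc2)c(OC)c1 | intermediate (not isolated)
7 | 2-[4-(benzyloxy)-3,5-dimethoxyphenoxy]acetic acid | OC(=O)COc1cc(OC)c(OCc2ccccc2)c(OC)c1 | intermediate
8 | methyl (2E)-3-methoxybut-2-enoate | COC(=O)/C=C(\C)OC | starting material
9 | 1,3-dimethoxy-1-(trimethylsilyloxy)buta-1,3-diene (ketene acetal geometry not controlled and without consequence) | C=C(OC)C=C(OC)O[Si](C)(C)C | intermediate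
10 | 2-[4-(benzyloxy)-3,5-dimethoxyphenoxy]acetyl chloride | ClC(=O)COc1cc(OC)c(OCc2ccccc2)c(OC)c1 | intermediate (not isolated)
11 | methyl (2E)-6-[4-(benzyloxy)-3,5-dimethoxyphenoxy]-3-methoxy-5-oxohex-2-enoate | COC(=O)/C=C(\CC(=O)COc1cc(OC)c(OCc2ccccc2)c(OC)c1)OC | intermediate
12 | 2-[4-(benzyloxy)-3,5-dimethoxyphenoxy]-5-methoxycyclohex-4-ene-1,3-dione (racemic at C2, centre lost on enolisation) | O=C1C=C(OC)CC(=O)C1Oc1cc(OC)c(OCc2ccccc2)c(OC)c1 | intermediate (not isolated)
13 | 2-[4-(benzyloxy)-3,5-dimethoxyphenoxy]-5-methoxybenzene-1,3-diol | COc1cc(O)c(Oc2cc(OC)c(OCc3ccccc3)c(OC)c2)c(O)c1 | intermediate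
14 | 2-[4-(benzyloxy)-3,5-dimethoxyphenoxy]-1,3,5-trimethoxybenzene | COc1cc(OC)c(Oc2cc(OC)c(OCc3ccccc3)c(OC)c2)c(OC)c1 | intermediate
15 | 2,6-dimethoxy-4-(2,4,6-trimethoxyphenoxy)phenol | COc1cc(OC)c(Oc2cc(OC)c(O)c(OC)c2)c(OC)c1 | intermediate
16 | (3,4,5-trimethoxyphenyl)boronic acid | COc1cc(B(O)O)cc(OC)c1OC | starting material
17 | 4-bromo-2,6-dimethoxyphenol | COc1cc(Br)cc(OC)c1O | starting material
18 | 5-bromo-1,3-dimethoxy-2-(3,4,5-trimethoxyphenoxy)benzene | COc1cc(Br)cc(OC)c1Oc1cc(OC)c(OC)c(OC)c1 | intermediate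
19 | [3,5-dimethoxy-4-(3,4,5-trimethoxyphenoxy)phenyl]lithium | COc1cc([Li])cc(OC)c1Oc1cc(OC)c(OC)c(OC)c1 | intermediate (not isolated)
20 | lithium [3,5-dimethoxy-4-(3,4,5-trimethoxyphenoxy)phenyl]tri(propan-2-yloxy)borate | COc1cc([B-](OC(C)C)(OC(C)C)OC(C)C)cc(OC)c1Oc1cc(OC)c(OC)c(OC)c1.[Li+] | intermediate (not isolated)
21 | [3,5-dimethoxy-4-(3,4,5-trimethoxyphenoxy)phenyl]boronic acid | COc1cc(B(O)O)cc(OC)c1Oc1cc(OC)c(OC)c(OC)c1 | intermediate
22 | 5-bromo-1,2,3-trimethoxybenzene | COc1cc(Br)cc(OC)c1OC | starting material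
23 | 1-bromo-2-[chloro(methoxy)methyl]-3,4,5-trimethoxybenzene | COC(Cl)c1c(Br)cc(OC)c(OC)c1OC | intermediate (not isolated)
24 | 6-bromo-2,3,4-trimethoxybenzaldehyde | COc1cc(Br)c(C=O)c(OC)c1OC | intermediate
25 | 6-(4-bromo-2,6-dimethoxyphenoxy)-2,3,4-trimethoxybenzaldehyde | COc1cc(Br)cc(OC)c1Oc1cc(OC)c(OC)c(OC)c1C=O | intermediate
26 | 6-(4-bromo-2,6-dimethoxyphenoxy)-2,3,4-trimethoxyphenyl formate | COc1cc(Br)cc(OC)c1Oc1cc(OC)c(OC)c(OC)c1OC=O | intermediate (not isolated)
27 | 6-(4-bromo-2,6-dimethoxyphenoxy)-2,3,4-trimethoxyphenol | COc1cc(Br)cc(OC)c1Oc1cc(OC)c(OC)c(OC)c1O | intermediate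
28 | 5-bromo-2-{2-[3,5-dimethoxy-4-(3,4,5-trimethoxyphenoxy)phenoxy]-3,4,5-trimethoxyphenoxy}-1,3-dimethoxybenzene | COc1cc(Br)cc(OC)c1Oc1cc(OC)c(OC)c(OC)c1Oc1cc(OC)c(Oc2cc(OC)c(OC)c(OC)c2)c(OC)c1 | intermediate
29 | pentadeca-O-methyl ether of the target | COc1cc(OC)c(Oc2cc(OC)c(Oc3cc(OC)c(Oc4cc(OC)c(OC)c(OC)c4Oc4cc(OC)c(Oc5cc(OC)c(OC)c(OC)c5)c(OC)c4)c(OC)c3)c(OC)c2)c(OC)c1 | intermediate
30 | CNP0175585.0 (achiral) | Oc1cc(O)c(Oc2cc(O)c(Oc3cc(O)c(Oc4cc(O)c(O)c(O)c4Oc4cc(O)c(Oc5cc(O)c(O)c(O)c5)c(O)c4)c(O)c3)c(O)c2)c(O)c1 | target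

Total step count: 16. Longest linear sequence: 9 steps (steps 1, 2, 3, 5, 6, 7, 8, 15 and 16, from 1 to 30).

Steps most likely to fail

Step 6 (Proposed new method). The C6 enolate may not reach C1 at a useful rate. Methoxide could then cut the C4–C5 bond in a retro-Claisen-type fragmentation, or the material could rest as the 4-methoxy-2-pyrone. The fallback uses known chemistry, sets out from 4 and returns at 14, and brings ring A in preformed. 1,3,5-Trimethoxybenzene is iodinated (NIS, MeCN, rt) to 2-iodo-1,3,5-trimethoxybenzene F1. F1 is then coupled with phenol 4 in an Ullmann diaryl ether synthesis (CuI, picolinic acid, K3PO4, DMSO, 100 °C), which should give 14 directly, so that the route continues with step 8.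

Step 15. Copper phenoxide formation and aryl transfer may be slow for the hindered, electron-rich phenoxide of 15, so that 28 is reduced to the arene or 15 is oxidised before the two couple. The fallback sets out from 28 and returns at 29, and changes the aryl donor from halide to boron. Bromine–lithium exchange on 28 (n-BuLi, THF, −78 °C) should give the CDEF aryllithium F2, triisopropyl borate converts it into the lithium triisopropoxyborate F3, and acidic hydrolysis releases the CDEF boronic acid F4. F4 and 15 are then joined by Chan–Lam O-arylation (Cu(OAc)2, pyridine, 4 Å MS, CH2Cl2, O2, rt) to give 29.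

Step 16. Cleavage may stop short at some of the fifteen ethers, and the free polyphenol, with its pyrogallol-type rings D and F, may be oxidised by air or lost on the stationary phase during isolation. The fallback sets out from 29 and returns at 30, and avoids isolating the free polyphenol in crude form. After the BBr3 treatment the crude material is peracetylated (Ac2O, pyridine, DMAP cat.) to the pentadeca-O-acetate F5. F5 is purified by chromatography as a stable neutral compound, where under-cleaved material separates, and transesterification (NaOMe cat., MeOH, Ar; acidic resin) then releases 30.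

Further compounds

F1 | step 6 | 2-iodo-1,3,5-trimethoxybenzene | COc1cc(OC)c(I)c(OC)c1
F2 | step 15 | [4-{2-[3,5-dimethoxy-4-(3,4,5-trimethoxyphenoxy)phenoxy]-3,4,5-trimethoxyphenoxy}-3,5-dimethoxyphenyl]lithium | COc1cc([Li])cc(OC)c1Oc1cc(OC)c(OC)c(OC)c1Oc1cc(OC)c(Oc2cc(OC)c(OC)c(OC)c2)c(OC)c1
F3 | step 15 | lithium [4-{2-[3,5-dimethoxy-4-(3,4,5-trimethoxyphenoxy)phenoxy]-3,4,5-trimethoxyphenoxy}-3,5-dimethoxyphenyl]tri(propan-2-yloxy)borate | COc1cc([B-](OC(C)C)(OC(C)C)OC(C)C)cc(OC)c1Oc1cc(OC)c(OC)c(OC)c1Oc1cc(OC)c(Oc2cc(OC)c(OC)c(OC)c2)c(OC)c1.[Li+]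
F4 | step 15 | [4-{2-[3,5-dimethoxy-4-(3,4,5-trimethoxyphenoxy)phenoxy]-3,4,5-trimethoxyphenoxy}-3,5-dimethoxyphenyl]boronic acid | COc1cc(B(O)O)cc(OC)c1Oc1cc(OC)c(OC)c(OC)c1Oc1cc(OC)c(Oc2cc(OC)c(OC)c(OC)c2)c(OC)c1
F5 | step 16 | pentadeca-O-acetate of 30 | CC(=O)Oc1cc(OC(C)=O)c(Oc2cc(OC(C)=O)c(Oc3cc(OC(C)=O)c(Oc4cc(OC(C)=O)c(OC(C)=O)c(OC(C)=O)c4Oc4cc(OC(C)=O)c(Oc5cc(OC(C)=O)c(OC(C)=O)c(OC(C)=O)c5)c(OC(C)=O)c4)c(OC(C)=O)c3)c(OC(C)=O)c2)c(OC(C)=O)c1
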